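**Retrosynthetic overview**

1. The pyran ring is made last: trichopsistide B ⇒ 4-hydroxy-6-methyl-2-pyrone + tricyclic ketal enone 15 (Michael addition, then hemiketal closure), leaving only a silyl ether to remove.
2. The dioxolane ring: 15 ⇒ mixed ethyl ketal 13 (PMB removal, exchange of OEt for the side-chain oxygen).
3. The route rests on the oxane ring (ring O, spiro-ketal C, ring-fusion C, pyronyl CH, CH2, O–CH bridgehead), read as the [4+2] adduct of an aldehyde C=O and a 1-ethoxydiene: 13 ⇒ diene 7 + aldehyde 12, forming the ring CH2–CH(O) bond and the O–C(ketal) bond.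
4. Diene 7 comes from 3-ethoxycyclohexenone (α′-acetoxylation, enzymatic resolution, silylation, iodination, Stille vinylation); aldehyde 12 comes from (S)-1,2-epoxyoctane.
5. Ring order: cyclohexane (bought) → oxane (step 10) → dioxolane (step 11) → pyran fused to the bought pyrone (step 12).

Key step: step 10

Assumption: the lipase in step 2 is taken to follow the empirical rule for secondary carbinols with the carbonyl flank as the large group, so the (R)-acetate is hydrolysed first; were the sense reversed, the recovered acetate would be carried on after mild methanolysis.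

Remark: the ketal carbon of 13 is drawn as one ethoxy anomer; the other anomer, if formed, is carried along because step 11 erases this centre.

**Route**

Step 1
Reactants: 1 3-ethoxycyclohex-2-en-1-one
Product: 2 rac-6-acetoxy-3-ethoxycyclohex-2-en-1-one
Conditions: Mn(OAc)3·2H2O (2.5 equiv), benzene or PhMe, reflux, Dean–Stark
Reagents that add atoms: manganese(III) acetate, CC(=O)[O-].CC(=O)[O-].CC(=O)[O-].[Mn+3]
Why: Mn(III)-mediated α′-acetoxylation of an enone, in which the Mn(III) enolate can form only at the single enolisable CH2 (C-6) and is acetoxylated there, giving the racemate.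

Step 2
Reactants: 2 rac-6-acetoxy-3-ethoxycyclohex-2-en-1-one
Product: 3 (R)-3-ethoxy-6-hydroxycyclohex-2-en-1-one
Conditions: Amano lipase PS, 0.1 M phosphate buffer pH 7/MTBE, rt, stopped below half conversion; chromatography
Reagents that add atoms: none
Why: Lipase-catalysed kinetic resolution by enantioselective ester hydrolysis, in which acyl–oxygen cleavage keeps the configuration of the fast (R)-acetate and the untouched (S)-acetate is separated, so the carbinol stereocentre is set by the enzyme.

Step 3
Reactants: 3 (R)-3-ethoxy-6-hydroxycyclohex-2-en-1-one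
Product: 4 (R)-6-[(tert-butyldimethylsilyl)oxy]-3-ethoxycyclohex-2-en-1-one
Conditions: TBSCl, imidazole, DMF, 0 °C → rt
Reagents that add atoms: tert-butyldimethylsilyl chloride, CC(C)(C)[Si](C)(C)Cl
Why: Standard silylation of a secondary alcohol under weakly basic conditions that should not enolise the α-oxy ketone.

Step 4
Reactants: 4 (R)-6-[(tert-butyldimethylsilyl)oxy]-3-ethoxycyclohex-2-en-1-one
Product: 5 (R)-6-[(tert-butyldimethylsilyl)oxy]-3-ethoxy-2-iodocyclohex-2-en-1-one
Conditions: NIS, MeCN, 0 °C → rt, dark
Reagents that add atoms: N-iodosuccinimide, O=C1CCC(=O)N1I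
Why: Electrophilic iodination at C-2, the nucleophilic α-carbon of the vinylogous ester, under neutral conditions that spare the silyl ether.

Step 5
Reactants: 5 (R)-6-[(tert-butyldimethylsilyl)oxy]-3-ethoxy-2-iodocyclohex-2-en-1-one; 6 tributyl(vinyl)stannane
Product: 7 (R)-6-[(tert-butyldimethylsilyl)oxy]-3-ethoxy-2-vinylcyclohex-2-en-1-one
Conditions: Pd2(dba)3 (2.5 mol %), AsPh3 (10 mol %), CuI (10 mol %), NMP, rt → 40 °C; used promptly
Reagents that add atoms: none
Why: Stille cross-coupling of an α-iodoenone with a vinylstannane, a neutral sp2–sp2 coupling that should leave the epimerisable α-silyloxy ketone untouched.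

Step 6
Reactants: 8 (S)-1,2-epoxyoctane
Product: 9 (S)-octane-1,2-diol
Conditions: KOH (2 M aq.), DMSO, 100 °C
Reagents that add atoms: water, O
Why: Base-mediated epoxide hydrolysis, in which hydroxide opens the oxirane by SN2 attack at the unsubstituted carbon so the stereocentre is not touched.

Step 7
Reactants: 9 (S)-octane-1,2-diol
Product: 10 (4S)-4-hexyl-2-(4-methoxyphenyl)-1,3-dioxolane (both acetal epimers)
Conditions: 4-MeOC6H4CH(OMe)2, PPTS (cat.), CH2Cl2, rt
Reagents that add atoms: 4-methoxybenzaldehyde dimethyl acetal, COc1ccc(C(OC)OC)cc1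
Why: Acid-catalysed transacetalisation of a 1,2-diol, driven by loss of methanol.

Step 8
Reactants: 10 (4S)-4-hexyl-2-(4-methoxyphenyl)-1,3-dioxolane
Product: 11 (S)-2-[(4-methoxybenzyl)oxy]octan-1-ol
Conditions: DIBAL-H, CH2Cl2, −78 → 0 °C; Rochelle salt
Reagents that add atoms: none
Why: Regioselective reductive opening of a p-methoxybenzylidene acetal, in which aluminium binds the less hindered primary oxygen and cleaves that C–O bond, leaving the PMB group on the secondary oxygen.

Step 9
Reactants: 11 (S)-2-[(4-methoxybenzyl)oxy]octan-1-ol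
Product: 12 (S)-2-[(4-methoxybenzyl)oxy]octanal
Conditions: Dess–Martin periodinane, NaHCO3, CH2Cl2, 0 °C → rt; used crude at once
Reagents that add atoms: none
Why: Dess–Martin oxidation under buffered, non-basic conditions chosen to avoid epimerisation of the α-alkoxy aldehyde.

Step 10
Reactants: 7 (R)-6-[(tert-butyldimethylsilyl)oxy]-3-ethoxy-2-vinylcyclohex-2-en-1-one; 12 (S)-2-[(4-methoxybenzyl)oxy]octanal
Product: 13 mixed ethyl ketal (2S,6R,8aR)-6-[(tert-butyldimethylsilyl)oxy]-8a-ethoxy-2-{(1S)-1-[(4-methoxybenzyl)oxy]heptyl}-2,3,6,7,8,8a-hexahydro-5H-chromen-5-one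
Conditions: 12 + MgBr2·OEt2 (1.5 equiv), CH2Cl2, −40 °C, 15 min; then 7 (1.3 equiv), −40 → 0 °C; Et3N, then aq. NaHCO3
Reagents that add atoms: none
Why: Proposed new method: MgBr2 holds the aldehyde oxygen and the α-PMB ether of 12 in a five-membered chelate, the terminal vinyl carbon of the 1-ethoxydiene 7 (pushed by the ring ethoxy group) attacks the aldehyde carbon to form the CH2–CH(O) bond, and the magnesium alkoxide then adds to the resulting ethoxy-oxocarbenium carbon to form the O–C(ketal) bond; this stepwise oxa-[4+2] is closest to the known MgBr2-promoted Mukaiyama-type hetero-Diels–Alder cyclocondensation of 1-alkoxydienes with α-alkoxy aldehydes, and the acyl group on the diene is the untested part. The oxane ring closes by 6-exo-trig attack of oxygen on the C=O+Et carbon. The new carbinol centre is controlled by the chelate, the diene approaching the aldehyde face opposite the hexyl group to give the syn (threo, S,S) pair of O–CH centres, while the ketal centre may form as either ethoxy anomer and is erased in step 11. The step needs attack through the vinyl terminus (C-2 of the vinylogous ester is fully substituted), C–O closure faster than proton loss from the oxocarbenium ion (intramolecular alkoxide, non-basic medium), and retention of the ethoxy group so that the two ring carbonyls stay differentiated (a mild halide Lewis acid at or below 0 °C that should not ionise the product ketal or cleave PMB or TBS).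

Step 11
Reactants: 13 mixed ethyl ketal
Product: 15 tricyclic ketal enone 10-exo-hexyl-4-[(tert-butyldimethylsilyl)oxy]-11,12-dioxatricyclo[7.2.1.0^1,6]dodec-6-en-5-one, via free carbinol 14 (not isolated)
Conditions: DDQ, CH2Cl2/pH 7 buffer, 0 °C; extract, dry; then CSA (10 mol %), 4 Å MS, CH2Cl2, 0 °C → rt, short
Reagents that add atoms: none
Why: Oxidative PMB cleavage followed by acid-catalysed intramolecular transketalisation, in which ionisation of the C–OEt bond gives the ring oxocarbenium ion and the freed hydroxyl captures it (five-membered dioxolane closure) from the only face its tether reaches, so the ketal carbon is fixed by the adjacent carbinol, the hexyl group ends exo, and mild, brief acid keeps O-capture ahead of proton loss.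

Step 12
Reactants: 15 tricyclic ketal enone; 16 4-hydroxy-6-methyl-2H-pyran-2-one
Product: 18 O-TBS-trichopsistide B (target skeleton with the secondary hydroxyl still silylated), via Michael adduct ketone 17 (not isolated)
Conditions: 16 (1.5 equiv), Et3N (0.2 equiv), MeCN, rt → 40–60 °C
Reagents that add atoms: none
Why: Amine-catalysed Michael addition of pyrone C-3 to the enone β-carbon followed by hemiketalisation of the released ketone with the pyrone 4-OH (a known pairing of 4-hydroxy-2-pyrones with enones), in which the pyrone should enter on the convex face anti to the dioxolane bridge, the ring-fusion CH is set by reversible ketonisation and hemiketal closure toward the isomer with its hydrogen syn to the bridge (pyran trans-fused to the cyclohexane, ring CH2 kept away from the pyrone carbonyl), and the hemiketal OH settles axial (anomeric effect).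

Step 13
Reactants: 18 O-TBS-trichopsistide B
Product: 19 trichopsistide B
Conditions: HF·pyridine, pyridine/THF, 0 °C → rt
Reagents that add atoms: none
Why: Fluoride-mediated desilylation under buffered conditions that should cleave only the Si–O bond and leave the bicyclic ketal, the hemiketal, the pyrone and every stereocentre untouched.

**Compound list**

1 | 3-ethoxycyclohex-2-en-1-one | CCOC1=CC(=O)CCC1 | starting material
2 | rac-6-acetoxy-3-ethoxycyclohex-2-en-1-one | CCOC1=CC(=O)C(OC(C)=O)CC1 | intermediate
3 | (R)-3-ethoxy-6-hydroxycyclohex-2-en-1-one | CCOC1=CC(=O)[C@H](O)CC1 | intermediate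
4 | (R)-6-[(tert-butyldimethylsilyl)oxy]-3-ethoxycyclohex-2-en-1-one | CCOC1=CC(=O)[C@H](O[Si](C)(C)C(C)(C)C)CC1 | intermediate
5 | (R)-6-[(tert-butyldimethylsilyl)oxy]-3-ethoxy-2-iodocyclohex-2-en-1-one | CCOC1=C(I)C(=O)[C@H](O[Si](C)(C)C(C)(C)C)CC1 | intermediate
6 | tributyl(vinyl)stannane | C=C[Sn](CCCC)(CCCC)CCCC | starting material
7 | (R)-6-[(tert-butyldimethylsilyl)oxy]-3-ethoxy-2-vinylcyclohex-2-en-1-one | CCOC1=C(C=C)C(=O)[C@H](O[Si](C)(C)C(C)(C)C)CC1 | intermediate
8 | (S)-1,2-epoxyoctane | CCCCCC[C@H]1CO1 | starting material
9 | (S)-octane-1,2-diol | CCCCCC[C@H](O)CO | intermediate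
10 | (4S)-4-hexyl-2-(4-methoxyphenyl)-1,3-dioxolane, acetal carbon as both epimers | CCCCCC[C@H]1COC(c2ccc(OC)cc2)O1 | intermediate
11 | (S)-2-[(4-methoxybenzyl)oxy]octan-1-ol | CCCCCC[C@H](OCc1ccc(OC)cc1)CO | intermediate
12 | (S)-2-[(4-methoxybenzyl)oxy]octanal | CCCCCC[C@H](OCc1ccc(OC)cc1)C=O | intermediate
13 | mixed ethyl ketal, (2S,6R,8aR)-6-[(tert-butyldimethylsilyl)oxy]-8a-ethoxy-2-{(1S)-1-[(4-methoxybenzyl)oxy]heptyl}-2,3,6,7,8,8a-hexahydro-5H-chromen-5-one | CCCCCC[C@H](OCc1ccc(OC)cc1)[C@@H]1CC=C2C(=O)[C@H](O[Si](C)(C)C(C)(C)C)CC[C@@]2(OCC)O1 | intermediate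
14 | free carbinol, 13 with the side-chain PMB ether replaced by OH | CCCCCC[C@H](O)[C@@H]1CC=C2C(=O)[C@H](O[Si](C)(C)C(C)(C)C)CC[C@@]2(OCC)O1 | intermediate
15 | tricyclic ketal enone, 10-exo-hexyl-4-[(tert-butyldimethylsilyl)oxy]-11,12-dioxatricyclo[7.2.1.0^1,6]dodec-6-en-5-one (6,8-dioxabicyclo[3.2.1]octene fused to the silyloxy cyclohexanone) | CCCCCC[C@@H]1O[C@]23CC[C@@H](O[Si](C)(C)C(C)(C)C)C(=O)C3=CC[C@@H]1O2 | intermediate
16 | 4-hydroxy-6-methyl-2H-pyran-2-one | Cc1cc(O)cc(=O)o1 | starting material
17 | Michael adduct ketone, pyrone C-3 on the former enone β-carbon anti to the dioxolane bridge, ring-fusion H syn to the bridge | CCCCCC[C@@H]1O[C@]23CC[C@@H](O[Si](C)(C)C(C)(C)C)C(=O)[C@@H]3[C@@H](C[C@@H]1O2)c4c(O)cc(C)oc4=O | intermediate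
18 | O-TBS-trichopsistide B | CCCCCC[C@@H]1O[C@]23CC[C@@H](O[Si](C)(C)C(C)(C)C)[C@@]4(O)Oc5cc(C)oc(=O)c5[C@H](C[C@@H]1O2)[C@H]34 | intermediate
19 | trichopsistide B | CCCCCC[C@@H]1O[C@]23CC[C@@H](O)[C@@]4(O)Oc5cc(C)oc(=O)c5[C@H](C[C@@H]1O2)[C@H]34 | target

**Totals**

Total step count: 13. Longest linear sequence: 9 steps (steps 1–5, then 10–13); the aldehyde branch (steps 6–9) joins at step 10.

**Steps most likely to fail**

1. Step 10 (Proposed new method). The ring carbonyl may make the diene too weak a nucleophile, the vinylogous-ester carbonyl may sequester the Lewis acid, or the oxocarbenium ion may lose a proton before C–O closure and give a ring-opened dienyl alcohol. The fallback uses known reactions, sets out from aldehyde 12 together with iodide 5, and returns at 13. Chelation-controlled addition of vinylmagnesium bromide to 12 (MgBr2·OEt2, CH2Cl2, −78 °C) should give the syn allylic alcohol (3S,4S)-4-[(4-methoxybenzyl)oxy]dec-1-en-3-ol F1. Hydroboration with excess 9-BBN gives the B-alkyl borane F2. B-alkyl Suzuki–Miyaura coupling with 5 (PdCl2(dppf), AsPh3, Cs2CO3, DMF/THF/H2O) gives the 2-alkyl vinylogous ester F3. Electrophilic selenenylation at C-2 (N-(phenylseleno)phthalimide, cat. CSA, CH2Cl2, a little EtOH) is an alkoxyselenation in which the carbinol oxygen captures the oxocarbenium ion, giving the α-phenylseleno mixed ketal F4. Oxidation (H2O2, pyridine, 0 °C) and selenoxide syn-elimination toward the only β-hydrogens, those of the ring CH2, gives 13.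

2. Step 11. The oxocarbenium ion may lose a proton from the ring CH2, or be attacked at its remote allylic terminus, and drain into conjugated vinylogous-ester isomers instead of closing the ketal; 15 may also isomerise the same way under prolonged acid. The fallback removes that driving force by a redox detour; it sets out from 13 and returns at 15. Luche reduction (NaBH4, CeCl3, MeOH, −78 °C) gives the allylic alcohol F5. DDQ then gives the diol F6, and catalytic PPTS closes the bicyclic ketal allylic alcohol F7; with no carbonyl present, no vinylogous ester can form. Dess–Martin oxidation then restores the enone and gives 15 under non-acidic conditions.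

3. Step 12. Ketonisation may occur from the wrong face at the ring-fusion carbon, addition to the hindered trisubstituted enone may be slow, or the base may epimerise the α-silyloxy ketone. The fallback changes the end-game to thermodynamic control on the unprotected substrate; it sets out from 15 and returns at 19. HF·pyridine gives the free α-hydroxy enone F8. Pyrone 16 is then added to F8 as the last step under equilibrating conditions (Et3N or EDDA, MeOH/MeCN, warm). There retro-Michael/Michael addition, enolisation and hemiketal opening are all reversible, and the natural isomer no longer has to carry an axial silyloxy group.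

**Further compounds**

F1 | step 10 | (3S,4S)-4-[(4-methoxybenzyl)oxy]dec-1-en-3-ol | CCCCCC[C@H](OCc1ccc(OC)cc1)[C@@H](O)C=C
F2 | step 10 | 9-{(3S,4S)-3-hydroxy-4-[(4-methoxybenzyl)oxy]decyl}-9-borabicyclo[3.3.1]nonane | CCCCCC[C@H](OCc1ccc(OC)cc1)[C@@H](O)CCB1C2CCCC1CCC2
F3 | step 10 | (R)-6-[(tert-butyldimethylsilyl)oxy]-3-ethoxy-2-{(3S,4S)-3-hydroxy-4-[(4-methoxybenzyl)oxy]decyl}cyclohex-2-en-1-one | CCCCCC[C@H](OCc1ccc(OC)cc1)[C@@H](O)CCC1=C(OCC)CC[C@@H](O[Si](C)(C)C(C)(C)C)C1=O
F4 | step 10 | 4a-phenylseleno analogue of 13 with a saturated oxane ring (selenium-bearing and ketal carbons as mixtures) | CCCCCC[C@H](OCc1ccc(OC)cc1)[C@@H]1CCC2([Se]c3ccccc3)C(=O)[C@H](O[Si](C)(C)C(C)(C)C)CCC2(OCC)O1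
F5 | step 11 | allylic alcohol from 1,2-reduction of 13 (new carbinol as a mixture) | CCCCCC[C@H](OCc1ccc(OC)cc1)[C@@H]1CC=C2C(O)[C@H](O[Si](C)(C)C(C)(C)C)CC[C@@]2(OCC)O1
F6 | step 11 | diol from PMB removal of F5 | CCCCCC[C@H](O)[C@@H]1CC=C2C(O)[C@H](O[Si](C)(C)C(C)(C)C)CC[C@@]2(OCC)O1
F7 | step 11 | bicyclic ketal allylic alcohol, 15 with the ketone reduced to CH–OH | CCCCCC[C@@H]1O[C@]23CC[C@@H](O[Si](C)(C)C(C)(C)C)C(O)C3=CC[C@@H]1O2
F8 | step 12 | desilylated tricyclic ketal enone, 15 with free secondary OH | CCCCCC[C@@H]1O[C@]23CC[C@@H](O)C(=O)C3=CC[C@@H]1O2
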